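**Strategy.** In labdane numbering, ring A (C1–C5, C10) carries only the C4 gem-dimethyl group, flanked by C5–H and the quaternary C10 methyl. This array is read as a 1,2,2-trimethylcyclopentane whose CMe2 carbon (C4) has moved from C10 to C5. Ionizing the (R)-mesylate of a 1-(1,2,2-trimethylcyclopentyl)carbinol bearing a 3-methylpenta-3,4-dienyl chain should enlarge the cyclopentane to ring A, set C5 by inversion and unveil the C10 cation. That cation closes ring B on the allene (trans fusion) and ends as the C8=C9 alkene with C11–Cl. A D-glycerate-derived allylsilane then adds C12–C16 with the (14S)-diol.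

Key step: step 6

Remark: compounds 3 and 5–9 are carried as the racemate or epimer pair at the cyclopentane quaternary carbon, because this centre becomes the planar C10 cation in step 6; 1-acetyl-2-methylcyclopentene and methyl (R)-glycerate acetonide are taken as commercial.

**Step 1**
Reactants: 1 1-(2-methylcyclopent-1-en-1-yl)ethan-1-one
Product: 3 1-(1,2,2-trimethylcyclopentyl)ethan-1-one (racemic), via lithium enolate 2 (not isolated)
Conditions: Me2CuLi (from MeLi and CuI), Et2O, −20 → 0 °C; then MeI (excess), DMPU, THF, 0 °C → rt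
Reagents that add atoms: lithium dimethylcuprate [Li+].C[Cu-]C; iodomethane CI
Why: Cuprate conjugate addition to the β,β-disubstituted enone creates the gem-dimethyl carbon and gives regiospecifically the tetrasubstituted enolate 2, whose C-methylation (conjugate addition–enolate alkylation) builds the adjacent quaternary carbon as a racemate, which is harmless because this centre is erased in step 6.

**Step 2**
Reactants: 3 1-(1,2,2-trimethylcyclopentyl)ethan-1-one; 4 1,4-dichlorobut-2-yne
Product: 6 6-chloro-1-(1,2,2-trimethylcyclopentyl)hex-4-yn-1-one, via lithium enolate 5 (not isolated)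
Conditions: LiN(iPr)2, THF, −78 °C; then added to 4 (3 equiv), DMPU, −78 → 0 °C
Reagents that add atoms: none
Why: Ketone 3 can enolize only toward its methyl group, so the lithium enolate alkylation (SN2 at one propargylic chloride of the excess dihalide) is regiodefined.

**Step 3**
Reactants: 6 6-chloro-1-(1,2,2-trimethylcyclopentyl)hex-4-yn-1-one
Product: 7 4-methyl-1-(1,2,2-trimethylcyclopentyl)hexa-4,5-dien-1-one
Conditions: Me2CuLi (from MeLi and CuI), Et2O, −78 → −30 °C
Reagents that add atoms: lithium dimethylcuprate [Li+].C[Cu-]C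
Why: Organocuprate anti-SN2′ substitution of the primary propargylic chloride delivers methyl to the distal alkyne carbon and gives the 1,1-disubstituted allene, while the hindered ketone should be inert to the cuprate at low temperature.

**Step 4**
Reactants: 7 4-methyl-1-(1,2,2-trimethylcyclopentyl)hexa-4,5-dien-1-one
Product: 8 (1R)-4-methyl-1-(1,2,2-trimethylcyclopentyl)hexa-4,5-dien-1-ol (both epimers at the ring quaternary carbon)
Conditions: (S)-2-methyl-CBS-oxazaborolidine (0.2 equiv), catecholborane, toluene, −40 → 0 °C; aqueous NaOH work-up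
Reagents that add atoms: none
Why: Corey–Bakshi–Shibata reduction in which the tert-alkyl group acts as the large and the CH2 chain as the small substituent, so the (S)-catalyst should give the (R)-carbinol for both ring epimers, and catecholborane leaves the allene untouched.

**Step 5**
Reactants: 8 (1R)-4-methyl-1-(1,2,2-trimethylcyclopentyl)hexa-4,5-dien-1-ol
Product: 9 (1R)-4-methyl-1-(1,2,2-trimethylcyclopentyl)hexa-4,5-dien-1-yl methanesulfonate
Conditions: MsCl, Et3N, CH2Cl2, −20 → 0 °C; used crude
Reagents that add atoms: methanesulfonyl chloride CS(=O)(=O)Cl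
Why: Sulfonylation through sulfene tolerates the hindered neopentylic secondary alcohol and turns it into a nucleofuge without touching the stereocentre.

**Step 6**
Reactants: 9 (1R)-4-methyl-1-(1,2,2-trimethylcyclopentyl)hexa-4,5-dien-1-yl methanesulfonate
Product: 12 (4aR,8aR)-1-(chloromethyl)-2,5,5,8a-tetramethyl-3,4,4a,5,6,7,8,8a-octahydronaphthalene (ent-drim-8-en-11-yl chloride), via ring-expanded cyclohexyl cation 10 (not isolated), via bicyclic allyl cation 11 (not isolated)
Conditions: Me2AlCl (2.5 equiv), CH2Cl2, −78 → −30 °C; aqueous NaHCO3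
Reagents that add atoms: dimethylaluminium chloride C[Al](C)Cl
Why: Proposed new method: Me2AlCl-assisted ionization of the mesylate should be concerted with an antiperiplanar 1,2-shift of the ring CMe2 carbon (C4) from the quaternary ring carbon (C10) to the carbinyl carbon (C5), a Wagner–Meerwein ring expansion giving tertiary cation 10, which is attacked by the central allene carbon (C9) to give allyl cation 11, which collapses with chloride from the aluminate at its primary terminus C11. The closest known reaction types are the solvolytic ring expansion of 1-(1-methylcyclopentyl)alkyl sulfonates, the second ring closure of stepwise biomimetic polyene cyclizations through this same monocyclic tertiary cation, allene-terminated cationic cyclization and organoaluminium-promoted ionization with chloride delivery, and only their merger in one operation is new. Ring A is not closed by cyclization but arises from the five-membered ring by insertion of C4 between C3 and C5, whereas ring B closes in a 6-endo mode at the central allene carbon through a chair-like transition state. C5 is set with inversion by the backside arrival of C4, so it is controlled by the carbinol centre from step 4, and C10 is set by substrate control because the equatorial side chain on C5 delivers C9 to the face that gives the trans-fused decalin, so both epimers of 9 converge. The step needs migration of the CMe2 carbon rather than the ring CH2 or the methyl group, which the higher migratory aptitude of the tertiary alkyl group and the relief of the vicinal quaternary–quaternary strain should secure, and it needs chloride capture at C11 rather than C8, which reversible ionization of the tertiary chloride should funnel to the primary chloride with the tetrasubstituted C8=C9 alkene.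

**Step 7**
Reactants: 13 methyl (4R)-2,2-dimethyl-1,3-dioxolane-4-carboxylate
Product: 15 (4S)-2,2-dimethyl-4-[3-(trimethylsilyl)prop-1-en-2-yl]-1,3-dioxolane, via bis(silylmethyl) carbinol 14 (not isolated)
Conditions: Me3SiCH2MgCl (3 equiv), CeCl3 (3 equiv), THF, −78 °C → rt; then silica gel, CH2Cl2, rt
Reagents that add atoms: (trimethylsilyl)methylmagnesium chloride C[Si](C)(C)C[Mg]Cl
Why: Double addition of the weakly basic organocerium reagent to the ester followed by Peterson elimination of carbinol 14 gives the 2-substituted allylsilane without epimerizing the α-alkoxy stereocentre (the descriptor changes from R to S only because the priorities change).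

**Step 8**
Reactants: 12 (4aR,8aR)-1-(chloromethyl)-2,5,5,8a-tetramethyl-3,4,4a,5,6,7,8,8a-octahydronaphthalene; 15 (4S)-2,2-dimethyl-4-[3-(trimethylsilyl)prop-1-en-2-yl]-1,3-dioxolane
Product: 16 (4S)-2,2-dimethyl-4-{4-[(4aR,8aR)-2,5,5,8a-tetramethyl-3,4,4a,5,6,7,8,8a-octahydronaphthalen-1-yl]but-1-en-2-yl}-1,3-dioxolane
Conditions: ZnCl2·OEt2 (0.3 equiv), CH2Cl2, −78 → −40 °C
Reagents that add atoms: none
Why: Lewis-acid-promoted allylation of an ionizable allylic chloride by an allylsilane (Hosomi–Sakurai-type SE2′ reaction) in which the regenerated allyl cation is attacked at its unhindered primary terminus C11 by the CH2= terminus of 15 and loss of the silyl group re-forms the C13=C16 methylene, with no stereocentre involved.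

**Step 9**
Reactants: 16 (4S)-2,2-dimethyl-4-{4-[(4aR,8aR)-2,5,5,8a-tetramethyl-3,4,4a,5,6,7,8,8a-octahydronaphthalen-1-yl]but-1-en-2-yl}-1,3-dioxolane
Product: 17 (2S)-3-methylidene-5-[(4aR,8aR)-2,5,5,8a-tetramethyl-3,4,4a,5,6,7,8,8a-octahydronaphthalen-1-yl]pentane-1,2-diol
Conditions: AcOH–H2O (4:1), 40 °C
Reagents that add atoms: none
Why: Mild acid-catalysed acetal hydrolysis should free the 1,2-diol without isomerizing either alkene or touching C14.

**Step 10**
Reactants: 17 (2S)-3-methylidene-5-[(4aR,8aR)-2,5,5,8a-tetramethyl-3,4,4a,5,6,7,8,8a-octahydronaphthalen-1-yl]pentane-1,2-diol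
Product: 18 (2S)-3-methylidene-5-[(4aR,8aR)-2,5,5,8a-tetramethyl-3,4,4a,5,6,7,8,8a-octahydronaphthalen-1-yl]pentane-1,2-diyl diacetate (target)
Conditions: Ac2O, pyridine, DMAP (cat.), CH2Cl2, 0 °C → rt
Reagents that add atoms: acetic anhydride CC(=O)OC(C)=O
Why: DMAP-catalysed acylation of the primary and the secondary allylic hydroxyl gives the diacetate with retention at C14.

**Compound list**
1 | 1-(2-methylcyclopent-1-en-1-yl)ethan-1-one (1-acetyl-2-methylcyclopentene) | CC(=O)C1=C(C)CCC1 | starting material
2 | lithium 1-(2,2-dimethylcyclopentylidene)ethan-1-olate | [Li+].[O-]C(C)=C1CCCC1(C)C | intermediate (not isolated)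
3 | 1-(1,2,2-trimethylcyclopentyl)ethan-1-one, racemic | CC(=O)C1(C)CCCC1(C)C | intermediate
4 | 1,4-dichlorobut-2-yne | ClCC#CCCl | starting material
5 | lithium 1-(1,2,2-trimethylcyclopentyl)ethen-1-olate | [Li+].[O-]C(=C)C1(C)CCCC1(C)C | intermediate (not isolated)
6 | 6-chloro-1-(1,2,2-trimethylcyclopentyl)hex-4-yn-1-one, racemic | ClCC#CCCC(=O)C1(C)CCCC1(C)C | intermediate
7 | 4-methyl-1-(1,2,2-trimethylcyclopentyl)hexa-4,5-dien-1-one, racemic | C=C=C(C)CCC(=O)C1(C)CCCC1(C)C | intermediate
8 | (1R)-4-methyl-1-(1,2,2-trimethylcyclopentyl)hexa-4,5-dien-1-ol, both epimers at the ring quaternary carbon | C=C=C(C)CC[C@@H](O)C1(C)CCCC1(C)C | intermediate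
9 | (1R)-4-methyl-1-(1,2,2-trimethylcyclopentyl)hexa-4,5-dien-1-yl methanesulfonate, both epimers at the ring quaternary carbon | C=C=C(C)CC[C@@H](OS(C)(=O)=O)C1(C)CCCC1(C)C | intermediate
10 | 1,3,3-trimethyl-2-(3-methylpenta-3,4-dien-1-yl)cyclohexan-1-ylium, ring-expanded tertiary cation with C2 (the future C5) configured as in 12 | C=C=C(C)CC[C@@H]1C(C)(C)CCC[C+]1C | intermediate (not isolated)
11 | [(4aR,8aR)-2,5,5,8a-tetramethyl-3,4,4a,5,6,7,8,8a-octahydronaphthalen-1-yl]methylium, allyl cation delocalized over C11, C9 and C8 | [CH2+]C1=C(C)CC[C@@H]2C(C)(C)CCC[C@@]12C | intermediate (not isolated)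
12 | (4aR,8aR)-1-(chloromethyl)-2,5,5,8a-tetramethyl-3,4,4a,5,6,7,8,8a-octahydronaphthalene (ent-drim-8-en-11-yl chloride) | ClCC1=C(C)CC[C@@H]2C(C)(C)CCC[C@@]12C | intermediate
13 | methyl (4R)-2,2-dimethyl-1,3-dioxolane-4-carboxylate | COC(=O)[C@H]1COC(C)(C)O1 | starting material
14 | 2-[(4R)-2,2-dimethyl-1,3-dioxolan-4-yl]-1,3-bis(trimethylsilyl)propan-2-ol | C[Si](C)(C)CC(O)(C[Si](C)(C)C)[C@H]1COC(C)(C)O1 | intermediate (not isolated)
15 | (4S)-2,2-dimethyl-4-[3-(trimethylsilyl)prop-1-en-2-yl]-1,3-dioxolane | C=C(C[Si](C)(C)C)[C@H]1COC(C)(C)O1 | intermediate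
16 | (4S)-2,2-dimethyl-4-{4-[(4aR,8aR)-2,5,5,8a-tetramethyl-3,4,4a,5,6,7,8,8a-octahydronaphthalen-1-yl]but-1-en-2-yl}-1,3-dioxolane | C=C(CCC1=C(C)CC[C@@H]2C(C)(C)CCC[C@@]12C)[C@H]1COC(C)(C)O1 | intermediate
17 | (2S)-3-methylidene-5-[(4aR,8aR)-2,5,5,8a-tetramethyl-3,4,4a,5,6,7,8,8a-octahydronaphthalen-1-yl]pentane-1,2-diol | C=C(CCC1=C(C)CC[C@@H]2C(C)(C)CCC[C@@]12C)[C@@H](CO)O | intermediate
18 | (2S)-3-methylidene-5-[(4aR,8aR)-2,5,5,8a-tetramethyl-3,4,4a,5,6,7,8,8a-octahydronaphthalen-1-yl]pentane-1,2-diyl diacetate | C=C(CCC1=C(C)CC[C@@H]2C(C)(C)CCC[C@@]12C)[C@@H](COC(C)=O)OC(C)=O | target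

**Step count.** Total: 10 steps. Longest linear sequence: 9 steps (steps 1–6 and 8–10); step 7 prepares the side-chain reagent.

**Steps most likely to fail**

1. Step 6 (proposed new method). The tertiary cation 10 may lose a proton or take up chloride before ring B closes, or allyl cation 11 may lose a proton instead of collapsing with chloride at C11. The fallback uses two discrete, known stages and sets out from 9. Buffered hydrolysis (acetone–water, CaCO3, 50 °C), a classical Wagner–Meerwein solvolysis with capture by water, should give (2R)-1,3,3-trimethyl-2-(3-methylpenta-3,4-dien-1-yl)cyclohexan-1-ol F1, in which ring A already exists and C5 is fixed. Re-ionization of this tertiary alcohol with SnCl4 in CH2Cl2 at −78 °C, a standard tertiary-carbinol-initiated cation–π cyclization with an allene terminator and chloride capture, should then close ring B and come back to the route at 12.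

2. Step 8. The allyl cation may lose a proton to a diene, be attacked at the tertiary terminus C8, or the Lewis acid may open the acetonide faster than the C–C bond forms. The fallback sets out from 12 and 13 and replaces the cationic coupling by enolate chemistry. Ester 13 is converted with MeNH(OMe)·HCl and iPrMgCl into (4R)-N-methoxy-N,2,2-trimethyl-1,3-dioxolane-4-carboxamide F2, and MeMgBr then gives 1-[(4R)-2,2-dimethyl-1,3-dioxolan-4-yl]ethan-1-one F3. Its kinetic lithium enolate (LiN(iPr)2, THF, −78 °C) is alkylated with 12 (NaI, DMPU) to give 1-[(4R)-2,2-dimethyl-1,3-dioxolan-4-yl]-3-[(4aR,8aR)-2,5,5,8a-tetramethyl-3,4,4a,5,6,7,8,8a-octahydronaphthalen-1-yl]propan-1-one F4. Wittig methylenation (Ph3P=CH2, THF, −78 → 0 °C) then comes back to the route at 16.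

3. Step 1. C-methylation of the hindered cuprate-derived enolate 2 may be slow, so that proton transfer to the product diverts methylation to the acetyl methyl group. The fallback sets out from 1. Conjugate addition of Me2CuLi in the presence of Me3SiCl and Et3N traps the adduct as trimethyl{[1-(2,2-dimethylcyclopentylidene)ethyl]oxy}silane F5, which is isolated. MeLi (THF, 0 °C) then unmasks a copper-free lithium enolate that is methylated with MeI and DMPU, coming back to the route at 3.

**Further compounds**
F1 | step 6 | (2R)-1,3,3-trimethyl-2-(3-methylpenta-3,4-dien-1-yl)cyclohexan-1-ol, either epimer at C1 | C=C=C(C)CC[C@@H]1C(C)(C)CCCC1(C)O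
F2 | step 8 | (4R)-N-methoxy-N,2,2-trimethyl-1,3-dioxolane-4-carboxamide | CON(C)C(=O)[C@H]1COC(C)(C)O1
F3 | step 8 | 1-[(4R)-2,2-dimethyl-1,3-dioxolan-4-yl]ethan-1-one | CC(=O)[C@H]1COC(C)(C)O1
F4 | step 8 | 1-[(4R)-2,2-dimethyl-1,3-dioxolan-4-yl]-3-[(4aR,8aR)-2,5,5,8a-tetramethyl-3,4,4a,5,6,7,8,8a-octahydronaphthalen-1-yl]propan-1-one | O=C(CCC1=C(C)CC[C@@H]2C(C)(C)CCC[C@@]12C)[C@H]1COC(C)(C)O1
F5 | step 1 | trimethyl{[1-(2,2-dimethylcyclopentylidene)ethyl]oxy}silane | CC(O[Si](C)(C)C)=C1CCCC1(C)C
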